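**Retrosynthetic overview**
1. The C6 ester is made last, by Yamaguchi acylation of macrocyclic alcohol 24 with (S)-2-methyloxirane-2-carboxylic acid 26.
2. Key step, chosen instead of the usual intermolecular Barbier reaction followed by RCM closure at C4=C5: an intramolecular Nozaki–Hiyama (Barbier) allylation of Z-enal 22 by its own 3-(bromomethyl)butenolide. It forms C6–C7, the ten-membered ring, the C6 and C7 stereocentres and the α-methylene lactone in one operation.
3. 22 comes from a butenolide made by RCM of a 2-(bromomethyl)acrylate, a 3(2H)-furanone made by Au-catalysed 5-endo-dig cyclisation of an α′-hydroxy ynone, and an ynone made by acetylide opening of lactone 12 with the commercial (Z)-enynol (source of 4Z).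
4. Lactone 12 (C8 and C10) comes from Seebach allylation of the L-lactic acid dioxolanone (C10), ozonolysis and ligand-controlled vinylzinc addition (C8).
5. Ring order: dioxolanone (auxiliary) → γ-lactone 12 (temporary) → 3(2H)-furanone → butenolide → ten-membered carbocycle, the butenolide becoming the α-methylene lactone.

Assumption: germacrane numbering (C1–C15) is used for locants; the target descriptors read from the SMILES are 4Z,6R,7R,8S,10R and 2′S.

**Route**

Step 1
Reactants: 1 (S)-lactic acid; 2 pivalaldehyde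
Product: 3 (2S,5S)-2-tert-butyl-5-methyl-1,3-dioxolan-4-one
Conditions: cat. p-TsOH, cat. H2SO4, pentane, reflux, Dean–Stark; recrystallise (pentane, −78 °C) to the pure cis isomer
Reagents that add atoms: none
Why: Seebach acetalisation (self-regeneration of stereocentres) gives mainly the cis acetal, whose new C2 centre (S) stores the lactate chirality and is purified by low-temperature crystallisation.

Step 2
Reactants: 3 (2S,5S)-2-tert-butyl-5-methyl-1,3-dioxolan-4-one; 4 allyl bromide
Product: 6 (2S,5R)-5-allyl-2-tert-butyl-5-methyl-1,3-dioxolan-4-one, via lithium enolate 5 (not isolated)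
Conditions: LDA (1.05 equiv), THF, −78 °C; then 4 (1.5 equiv), −78 → −30 °C
Reagents that add atoms: none
Why: Seebach SRS enolate alkylation, in which the planar enolate is allylated anti to the tert-butyl group, so allyl replaces H with retention and sets the future C10 quaternary centre (R).

Step 3
Reactants: 6 (2S,5R)-5-allyl-2-tert-butyl-5-methyl-1,3-dioxolan-4-one
Product: 8 (2S,5R)-2-tert-butyl-5-methyl-5-(2-oxoethyl)-1,3-dioxolan-4-one, via ozonide 7 (not isolated)
Conditions: O3, CH2Cl2, −78 °C; then PPh3, −78 °C → rt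
Reagents that add atoms: ozone [O-][O+]=O
Why: Ozonolysis with reductive work-up cleaves the only alkene to the C8 aldehyde without touching the acetal or the quaternary centre.

Step 4
Reactants: 8 (2S,5R)-2-tert-butyl-5-methyl-5-(2-oxoethyl)-1,3-dioxolan-4-one; 9 vinylmagnesium bromide
Product: 12 (3R,5S)-3-hydroxy-3-methyl-5-vinyloxolan-2-one, via divinylzinc 10 (not isolated), via hydroxy dioxolanone 11 (not isolated)
Conditions: 9 (3 equiv), ZnCl2 (1.5 equiv), THF/toluene, then 1,4-dioxane (removes Mg salts); (+)-MIB (10 mol%, the antipode that directs Re-face attack), 8, toluene, −20 °C; 1 M HCl work-up; then cat. CSA, CH2Cl2, rt; chromatography removes the minor cis lactone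
Reagents that add atoms: none
Why: Catalytic asymmetric vinylzinc addition (amino-alcohol-catalysed organozinc addition) delivers vinyl to the Re face of the aldehyde to set C8 (S) under ligand control, and the new hydroxyl then transacylates onto the dioxolanone (5-exo lactonisation) with loss of pivalaldehyde, so any C8 epimer is removed as the separable cis lactone.

Step 5
Reactants: 13 (Z)-3-methylpent-2-en-4-yn-1-ol
Product: 14 tert-butyldimethyl{[(2Z)-3-methylpent-2-en-4-yn-1-yl]oxy}silane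
Conditions: TBSCl (1.1 equiv), imidazole (2 equiv), DMF, 0 °C → rt
Reagents that add atoms: tert-butyldimethylsilyl chloride CC(C)(C)[Si](C)(C)Cl
Why: Standard silylation of the primary alcohol leaves the purchased Z alkene (the future 4Z) and the terminal alkyne untouched.

Step 6
Reactants: 12 (3R,5S)-3-hydroxy-3-methyl-5-vinyloxolan-2-one; 14 tert-butyldimethyl{[(2Z)-3-methylpent-2-en-4-yn-1-yl]oxy}silane
Product: 16 (3S,5R,9Z)-11-(tert-butyldimethylsilyloxy)-3,5-dihydroxy-5,9-dimethylundeca-1,9-dien-7-yn-6-one, via lithium acetylide 15 (not isolated)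
Conditions: 14 (2.3 equiv), n-BuLi (2.2 equiv), THF, −78 °C; then 12, −78 → −30 °C; AcOH quench at −78 °C
Reagents that add atoms: none
Why: Acetylide addition to a lactone, in which one equivalent deprotonates the tertiary OH and the next adds once to the lactone carbonyl, the tetrahedral lithium alkoxide surviving until the cold quench and then releasing the α′-hydroxy ynone and the C8 alcohol with both stereocentres untouched.

Step 7
Reactants: 16 (3S,5R,9Z)-11-(tert-butyldimethylsilyloxy)-3,5-dihydroxy-5,9-dimethylundeca-1,9-dien-7-yn-6-one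
Product: 17 (2R)-2-[(2S)-2-hydroxybut-3-en-1-yl]-2-methyl-5-[(2Z)-4-(tert-butyldimethylsilyloxy)but-2-en-2-yl]furan-3(2H)-one
Conditions: (Ph3P)AuNTf2 (3 mol%), toluene, rt
Reagents that add atoms: none
Why: Gold(I)-catalysed 5-endo-dig cycloisomerisation of an α′-hydroxy ynone (tertiary C10–OH onto the activated alkyne, then protodeauration) gives the 3(2H)-furanone, and C10 keeps its configuration because no bond to it is broken.

Step 8
Reactants: 17 (2R)-2-[(2S)-2-hydroxybut-3-en-1-yl]-2-methyl-5-[(2Z)-4-(tert-butyldimethylsilyloxy)but-2-en-2-yl]furan-3(2H)-one; 18 2-(bromomethyl)acrylic acid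
Product: 19 (2S)-1-{(2R)-2-methyl-3-oxo-5-[(2Z)-4-(tert-butyldimethylsilyloxy)but-2-en-2-yl]-2,3-dihydrofuran-2-yl}but-3-en-2-yl 2-(bromomethyl)prop-2-enoate
Conditions: 18 (1.5 equiv), DIC (1.5 equiv), DMAP (10 mol%), CH2Cl2, 0 °C
Reagents that add atoms: none
Why: Steglich esterification of the only free hydroxyl (C8–OH) proceeds with retention at C8.

Step 9
Reactants: 19 (2S)-1-{(2R)-2-methyl-3-oxo-5-[(2Z)-4-(tert-butyldimethylsilyloxy)but-2-en-2-yl]-2,3-dihydrofuran-2-yl}but-3-en-2-yl 2-(bromomethyl)prop-2-enoate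
Product: 20 (5S)-3-(bromomethyl)-5-{[(2R)-2-methyl-3-oxo-5-[(2Z)-4-(tert-butyldimethylsilyloxy)but-2-en-2-yl]-2,3-dihydrofuran-2-yl]methyl}furan-2(5H)-one
Conditions: Grubbs II (5 mol%), CH2Cl2 (5 mM), 40 °C
Reagents that add atoms: none
Why: Ring-closing metathesis between the vinyl group and the 2-substituted acrylate closes the five-membered butenolide, while the trisubstituted conjugated C4=C5 and the furanone alkene are too hindered and electron-poor to react.

Step 10
Reactants: 20 (5S)-3-(bromomethyl)-5-{[(2R)-2-methyl-3-oxo-5-[(2Z)-4-(tert-butyldimethylsilyloxy)but-2-en-2-yl]-2,3-dihydrofuran-2-yl]methyl}furan-2(5H)-one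
Product: 21 (5S)-3-(bromomethyl)-5-{[(2R)-5-[(2Z)-4-hydroxybut-2-en-2-yl]-2-methyl-3-oxo-2,3-dihydrofuran-2-yl]methyl}furan-2(5H)-one
Conditions: 48% aq HF, MeCN, 0 °C
Reagents that add atoms: none
Why: Acidic fluoride desilylation of the primary allylic TBS ether is used because basic fluoride (TBAF) would attack the allylic bromide and could epimerise the butenolide γ-centre C8.

Step 11
Reactants: 21 (5S)-3-(bromomethyl)-5-{[(2R)-5-[(2Z)-4-hydroxybut-2-en-2-yl]-2-methyl-3-oxo-2,3-dihydrofuran-2-yl]methyl}furan-2(5H)-one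
Product: 22 (2Z)-3-[(5R)-5-{[(2S)-4-(bromomethyl)-5-oxo-2,5-dihydrofuran-2-yl]methyl}-5-methyl-4-oxo-4,5-dihydrofuran-2-yl]but-2-enal
Conditions: Dess–Martin periodinane (1.3 equiv), CH2Cl2, 0 °C; used at once
Reagents that add atoms: none
Why: Dess–Martin oxidation of the allylic alcohol under neutral, non-nucleophilic conditions keeps the Z geometry and the allylic bromide intact.

Step 12
Reactants: 22 (2Z)-3-[(5R)-5-{[(2S)-4-(bromomethyl)-5-oxo-2,5-dihydrofuran-2-yl]methyl}-5-methyl-4-oxo-4,5-dihydrofuran-2-yl]but-2-enal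
Product: 24 (4Z,6R,7S,8S,10R)-6-hydroxy-3,10-epoxy-1-oxogermacra-2,4,11(13)-trien-12,8-olide, via allylchromium species 23 (not isolated)
Conditions: CrCl2 (6 equiv), degassed THF, rt; 22 added by syringe pump over 10 h (final 2 mM); H2O quench
Reagents that add atoms: none
Why: Intramolecular Nozaki–Hiyama (Barbier-type) allylation, in which the allylchromium(III) formed from the bromomethylbutenolide adds through its γ-carbon C7 to the enal via a chair Zimmerman–Traxler transition state, on the butenolide face anti to C9 (trans lactone, C7) and with the enal residue equatorial (6,7-anti, C6 R), closing the ten-membered ring and unveiling the α-methylene lactone in one step (C7 has the target geometry; its label is S here only because of CIP priorities).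

Step 13
Reactants: 25 (R)-2-methylglycidol
Product: 26 (S)-2-methyloxirane-2-carboxylic acid
Conditions: TEMPO (10 mol%), PhI(OAc)2 (2.2 equiv), MeCN/H2O 1:1, 0 °C → rt
Reagents that add atoms: water O
Why: TEMPO/BAIB oxidation of the primary alcohol through the aldehyde hydrate gives the acid without touching the epoxide or its quaternary centre (R becomes S only through CIP priorities).

Step 14
Reactants: 24 (4Z,6R,7S,8S,10R)-6-hydroxy-3,10-epoxy-1-oxogermacra-2,4,11(13)-trien-12,8-olide; 26 (S)-2-methyloxirane-2-carboxylic acid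
Product: 28 CNP0321429.1 (4Z,6R,7R,8S,10R)-6-[(2S)-2-methyloxirane-2-carbonyloxy]-3,10-epoxy-1-oxogermacra-2,4,11(13)-trien-12,8-olide, via mixed anhydride 27 (not isolated)
Conditions: 26 (2 equiv), 2,4,6-trichlorobenzoyl chloride (2 equiv), Et3N (2.5 equiv), toluene, rt, 1 h; then 24, DMAP (0.3 equiv), 0 °C → rt
Reagents that add atoms: none
Why: Yamaguchi esterification acylates the C6 hydroxyl through the aliphatic carbonyl of the mixed anhydride with retention at every stereocentre, the low DMAP loading limiting translactonisation and conjugate addition to the α-methylene lactone.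

**Compound list**
1 | (S)-lactic acid | C[C@H](O)C(=O)O | starting material
2 | pivalaldehyde | CC(C)(C)C=O | starting material
3 | (2S,5S)-2-tert-butyl-5-methyl-1,3-dioxolan-4-one (cis) | CC(C)(C)[C@H]1O[C@@H](C)C(=O)O1 | intermediate
4 | allyl bromide | C=CCBr | starting material
5 | lithium enolate of 3 (not isolated) | CC(C)(C)[C@H]1OC(C)=C([O-])O1.[Li+] | intermediate
6 | (2S,5R)-5-allyl-2-tert-butyl-5-methyl-1,3-dioxolan-4-one | CC(C)(C)[C@H]1O[C@@](CC=C)(C)C(=O)O1 | intermediate
7 | ozonide (1,2,4-trioxolane) of 6, mixture at the trioxolane carbon (not isolated) | CC(C)(C)[C@H]1O[C@@](CC2OCOO2)(C)C(=O)O1 | intermediate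
8 | (2S,5R)-2-tert-butyl-5-methyl-5-(2-oxoethyl)-1,3-dioxolan-4-one | CC(C)(C)[C@H]1O[C@@](CC=O)(C)C(=O)O1 | intermediate
9 | vinylmagnesium bromide | C=C[Mg]Br | starting material
10 | divinylzinc (not isolated) | C=C[Zn]C=C | intermediate
11 | (2S,5R)-2-tert-butyl-5-[(2S)-2-hydroxybut-3-en-1-yl]-5-methyl-1,3-dioxolan-4-one (not isolated) | CC(C)(C)[C@H]1O[C@@](C[C@H](O)C=C)(C)C(=O)O1 | intermediate
12 | (3R,5S)-3-hydroxy-3-methyl-5-vinyloxolan-2-one (OH and vinyl trans) | C=C[C@@H]1C[C@@](C)(O)C(=O)O1 | intermediate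
13 | (Z)-3-methylpent-2-en-4-yn-1-ol | C#C/C(C)=C\CO | starting material
14 | tert-butyldimethyl{[(2Z)-3-methylpent-2-en-4-yn-1-yl]oxy}silane | C#C/C(C)=C\CO[Si](C)(C)C(C)(C)C | intermediate
15 | lithium acetylide of 14 (not isolated) | [Li+].[C-]#C/C(C)=C\CO[Si](C)(C)C(C)(C)C | intermediate
16 | (3S,5R,9Z)-11-(tert-butyldimethylsilyloxy)-3,5-dihydroxy-5,9-dimethylundeca-1,9-dien-7-yn-6-one | C=C[C@@H](O)C[C@@](C)(O)C(=O)C#C/C(C)=C\CO[Si](C)(C)C(C)(C)C | intermediate
17 | (2R)-2-[(2S)-2-hydroxybut-3-en-1-yl]-2-methyl-5-[(2Z)-4-(tert-butyldimethylsilyloxy)but-2-en-2-yl]furan-3(2H)-one | C=C[C@@H](O)C[C@@]1(C)OC(/C(C)=C\CO[Si](C)(C)C(C)(C)C)=CC1=O | intermediate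
18 | 2-(bromomethyl)acrylic acid | C=C(CBr)C(=O)O | starting material
19 | 2-(bromomethyl)acrylate ester of 17 at the (2S)-carbinol | C=C[C@@H](OC(=O)C(=C)CBr)C[C@@]1(C)OC(/C(C)=C\CO[Si](C)(C)C(C)(C)C)=CC1=O | intermediate
20 | (5S)-3-(bromomethyl)-5-{[(2R)-2-methyl-3-oxo-5-[(2Z)-4-(tert-butyldimethylsilyloxy)but-2-en-2-yl]-2,3-dihydrofuran-2-yl]methyl}furan-2(5H)-one | BrCC1=C[C@H](C[C@@]2(C)OC(/C(C)=C\CO[Si](C)(C)C(C)(C)C)=CC2=O)OC1=O | intermediate
21 | (5S)-3-(bromomethyl)-5-{[(2R)-5-[(2Z)-4-hydroxybut-2-en-2-yl]-2-methyl-3-oxo-2,3-dihydrofuran-2-yl]methyl}furan-2(5H)-one | BrCC1=C[C@H](C[C@@]2(C)OC(/C(C)=C\CO)=CC2=O)OC1=O | intermediate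
22 | (2Z)-3-[(5R)-5-{[(2S)-4-(bromomethyl)-5-oxo-2,5-dihydrofuran-2-yl]methyl}-5-methyl-4-oxo-4,5-dihydrofuran-2-yl]but-2-enal | BrCC1=C[C@H](C[C@@]2(C)OC(/C(C)=C\C=O)=CC2=O)OC1=O | intermediate
23 | allylchromium(III) dichloride derived from 22 (not isolated) | Cl[Cr](Cl)CC1=C[C@H](C[C@@]2(C)OC(/C(C)=C\C=O)=CC2=O)OC1=O | intermediate
24 | (4Z,6R,7S,8S,10R)-6-hydroxy-3,10-epoxy-1-oxogermacra-2,4,11(13)-trien-12,8-olide (the target without its acyl group) | C=C1C(=O)O[C@H]2C[C@@]3(C)OC(=CC3=O)/C(C)=C\[C@@H](O)[C@H]12 | intermediate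
25 | (R)-2-methylglycidol, (2R)-(2-methyloxiran-2-yl)methanol | OC[C@]1(C)CO1 | starting material
26 | (S)-2-methyloxirane-2-carboxylic acid | OC(=O)[C@]1(C)CO1 | intermediate
27 | mixed anhydride of 26 with 2,4,6-trichlorobenzoic acid (not isolated) | O=C(OC(=O)c1c(Cl)cc(Cl)cc1Cl)[C@]2(C)CO2 | intermediate
28 | CNP0321429.1, (4Z,6R,7R,8S,10R)-6-[(2S)-2-methyloxirane-2-carbonyloxy]-3,10-epoxy-1-oxogermacra-2,4,11(13)-trien-12,8-olide | C=C1C(=O)O[C@H]2C[C@@]3(C)OC(=CC3=O)/C(C)=C\[C@@H](OC(=O)[C@]3(C)CO3)[C@H]12 | target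

**Totals**
Total step count: 14. Longest linear sequence: 12 steps (1, 2, 3, 4, 6, 7, 8, 9, 10, 11, 12, 14).

**Three steps most likely to fail**

Step 12 (macrocyclising Barbier allylation). The risks are oligomerisation, closure to the cis-lactone or the 6-epimer, and translactonisation of the chromium alkoxide. The fallback moves the ring closure to C4=C5 and makes the C6–C7 bond intermolecularly; it sets out from 12 and comes back at 24. The lithium acetylide of commercial 2-methylbut-1-en-3-yne is added to 12 as in step 6 to give (3S,5R)-3,5-dihydroxy-5,9-dimethyldeca-1,9-dien-7-yn-6-one F1. Gold cyclisation as in step 7 gives (2R)-2-[(2S)-2-hydroxybut-3-en-1-yl]-2-methyl-5-(prop-1-en-2-yl)furan-3(2H)-one F2. Esterification with 18 gives its 2-(bromomethyl)acrylate F3, and RCM gives (5S)-3-(bromomethyl)-5-{[(2R)-2-methyl-3-oxo-5-(prop-1-en-2-yl)-2,3-dihydrofuran-2-yl]methyl}furan-2(5H)-one F4. An intermolecular Barbier reaction of F4 with acrolein (Zn, THF/aq NH4Cl), where the trans,anti outcome is the expected one, gives (4S,5S)-4-[(1R)-1-hydroxyprop-2-en-1-yl]-3-methylidene-5-{[(2R)-2-methyl-3-oxo-5-(prop-1-en-2-yl)-2,3-dihydrofuran-2-yl]methyl}oxolan-2-one F5. A macrocyclising RCM between its isopropenyl and vinyl groups (Hoveyda–Grubbs II, toluene, 80 °C, 1 mM) forms C4=C5, with Z enforced by the ring, and returns to 24.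

Step 4 (ligand-controlled vinylation). The risks are modest or mismatched selectivity on an α-unbranched aldehyde and loss of material as the cis lactone. The fallback takes C8 from the chiral pool; it sets out from 3 and comes back at 12. (S)-Glycidol is converted (Tf2O, 2,6-lutidine, CH2Cl2, −78 °C) into (R)-glycidyl triflate F6. The lithium enolate of 3 (LDA, THF, −78 °C) is alkylated by F6 at the triflate carbon, anti to tert-butyl, to give (2S,5R)-2-tert-butyl-5-methyl-5-{[(2S)-oxiran-2-yl]methyl}-1,3-dioxolan-4-one F7. Excess dimethylsulfonium methylide (Me3S+ I−, n-BuLi, THF, −10 °C) opens the epoxide at its CH2 terminus and eliminates to the allylic alkoxide (one-carbon homologation of an epoxide to an allylic alcohol). This alkoxide lactonises with loss of pivalaldehyde and returns to 12.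

Step 9 (RCM of the 2-(bromomethyl)acrylate). The risks are a slow reaction at the 1,1-disubstituted electron-poor alkene and catalyst loss to the allylic bromide. The fallback closes the ring without C13 and adds that carbon afterwards; it sets out from 17 and comes back at 20. Acylation of 17 with acryloyl chloride (i-Pr2NEt, CH2Cl2, −78 °C) gives the acrylate ester F8. RCM (Grubbs II, CH2Cl2, 40 °C) gives the α-unsubstituted butenolide F9. A Morita–Baylis–Hillman reaction with aqueous formaldehyde (cat. PMe3, THF/H2O, rt) gives the 3-(hydroxymethyl)butenolide F10. Appel bromination (CBr4, PPh3, CH2Cl2, 0 °C) returns to 20.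

Further compounds
F1 | step 12 | (3S,5R)-3,5-dihydroxy-5,9-dimethyldeca-1,9-dien-7-yn-6-one | C=C[C@@H](O)C[C@@](C)(O)C(=O)C#CC(C)=C
F2 | step 12 | (2R)-2-[(2S)-2-hydroxybut-3-en-1-yl]-2-methyl-5-(prop-1-en-2-yl)furan-3(2H)-one | C=C[C@@H](O)C[C@@]1(C)OC(C(C)=C)=CC1=O
F3 | step 12 | 2-(bromomethyl)acrylate ester of F2 | C=C[C@@H](OC(=O)C(=C)CBr)C[C@@]1(C)OC(C(C)=C)=CC1=O
F4 | step 12 | (5S)-3-(bromomethyl)-5-{[(2R)-2-methyl-3-oxo-5-(prop-1-en-2-yl)-2,3-dihydrofuran-2-yl]methyl}furan-2(5H)-one | BrCC1=C[C@H](C[C@@]2(C)OC(C(C)=C)=CC2=O)OC1=O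
F5 | step 12 | (4S,5S)-4-[(1R)-1-hydroxyprop-2-en-1-yl]-3-methylidene-5-{[(2R)-2-methyl-3-oxo-5-(prop-1-en-2-yl)-2,3-dihydrofuran-2-yl]methyl}oxolan-2-one | C=C1C(=O)O[C@@H](C[C@@]2(C)OC(C(C)=C)=CC2=O)[C@@H]1[C@H](O)C=C
F6 | step 4 | (R)-glycidyl triflate | FC(F)(F)S(=O)(=O)OC[C@H]1CO1
F7 | step 4 | (2S,5R)-2-tert-butyl-5-methyl-5-{[(2S)-oxiran-2-yl]methyl}-1,3-dioxolan-4-one | CC(C)(C)[C@H]1O[C@@](C[C@H]2CO2)(C)C(=O)O1
F8 | step 9 | acrylate ester of 17 | C=C[C@@H](OC(=O)C=C)C[C@@]1(C)OC(/C(C)=C\CO[Si](C)(C)C(C)(C)C)=CC1=O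
F9 | step 9 | (5S)-5-{[(2R)-2-methyl-3-oxo-5-[(2Z)-4-(tert-butyldimethylsilyloxy)but-2-en-2-yl]-2,3-dihydrofuran-2-yl]methyl}furan-2(5H)-one | O=C1C=C[C@H](C[C@@]2(C)OC(/C(C)=C\CO[Si](C)(C)C(C)(C)C)=CC2=O)O1
F10 | step 9 | (5S)-3-(hydroxymethyl)-5-{[(2R)-2-methyl-3-oxo-5-[(2Z)-4-(tert-butyldimethylsilyloxy)but-2-en-2-yl]-2,3-dihydrofuran-2-yl]methyl}furan-2(5H)-one | OCC1=C[C@H](C[C@@]2(C)OC(/C(C)=C\CO[Si](C)(C)C(C)(C)C)=CC2=O)OC1=O
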